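(The numbers of this flask were drawn at random within sensible limits; the flask was simulated.)

The ratio I had to find was nucleophile to electrophile, in equivalents, for a flask that stands at 50% reacted after 5.0 h.

    electrophile + nucleophile → acid set free + product (k1 = 0.140 M⁻¹ min⁻¹)
    nucleophile + acid set free ⇌ protonated nucleophile, settled at all times (K2 = 115 M⁻¹)
    acid set free → by-product carried off (k3 = 0.0461 min⁻¹)
    gas ⇌ free base, rate k4*(csat - [free base]) (k4 = 0.0784 min⁻¹, csat = 15 mM)
    acid set free + free base ⇌ salt of the base, settled at all times (K5 = 3.01 × 10⁶ M⁻¹)

electrophile 0.13 M; gas 15 mM (held); time 5.0 h

- the equivalents of nucleophile at which the part of the electrophile that has reacted at 5.0 h is just 50%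

- at the start none of free base is dissolved
- the amount of nucleophile is what is sought; it is there from the start
- run time (flask): 5.0 h

I first checked the acid. The gas could feed free base at up to 1.18 mM min⁻¹. Over the run that came to 5.43 times the acid set free at the mark. So I reckoned with free nucleophile and the first step as written.

I carried one number, the clock number D: the rate constant of the first step times the charged electrophile times the run time, 5.46. Let n be the equivalents of nucleophile.

The two react one to one, so n lay above 0.500 equiv. Up to the mark, the electrophile stood at or above half its charge. The nucleophile therefore fell at least as fast as a pseudo-first-order decay, and its free share was at most 6.52%. That put n below 0.535 equiv.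

I then computed only the excess over the floor. Integrating the first step gave n − 0.5 = 0.5·n·exp(−D(1 − n)). One pass from the floor gave 0.516, and a second gave 0.518 equiv.

The forecast gave 0.519 equiv, inside my bracket, and held that “Base therefore keeps up after the first few minutes”.

The simulation gave 0.519 equiv. In this flask, 19.9% of the electrophile was used at 0.500 h, and the first step had half its turnover done by 0.705 h. The passage of gas into free base ran alongside it, half done by 0.716 h. D put the free nucleophile at 3.56% of the charge, and this flask held 3.61% at 5.00 h. For a second flask with a quarter more nucleophile than the simulated answer, 0.648 equiv, the same D gave 61.1% reacted, and that flask reached 61.1%.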